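The butenolide ring O1–C2–C3–C4–C5 is cut between C4 (the enol‑ester carbon) and C5 (the ylidene carbon). C4 is a masked ketone lying 1,3 to C6 across the exocyclic C5=C6 enol‑ester alkene, which is the pattern left by a nitrile oxide–alkene cycloaddition. The key step is therefore an intramolecular nitrile oxide cycloaddition of a (Z)‑1‑alkenyl 2‑methyl‑3‑nitropropanoate. In one operation it forms C4–C5, closes the lactone, brings C4 to the ketone level and copies the Z enol‑ester geometry into the C5/C6 relative configuration. N–O cleavage, O4‑stearoylation and a stereospecific syn dehydration should then give the contra‑thermodynamic E ylidene.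

Key step: step 13

Assumption: the exocyclic C5=C6 bond is taken as E exactly as drawn (C7, the methyl‑bearing S stereocentre next to the exocyclic CH C6, is cis to C4 and trans to O1); this is the less stable isomer, so it is made stereospecifically.

Step 1
Reactants: 1 (2E,6E)-3,7,11-trimethyldodeca-2,6,10-trien-1-yl acetate (farnesyl acetate)
Product: 2 (2E,6E,10E)-12-hydroxy-3,7,11-trimethyldodeca-2,6,10-trien-1-yl acetate
Conditions: SeO2 (0.3 equiv), t-BuOOH (3 equiv), salicylic acid (0.1 equiv), CH2Cl2, 0 °C to rt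
Reagents that add atoms: tert-butyl hydroperoxide CC(C)(C)OO (terminal oxidant; its oxygen is passed on by catalytic selenium dioxide O=[Se]=O)
Why: Riley-type allylic oxidation (ene reaction, then [2,3]-sigmatropic shift) should select the E-methyl group of the terminal trisubstituted alkene, the inner alkenes being less reactive and the one next to the acetate deactivated.

Step 2
Reactants: 2 (2E,6E,10E)-12-hydroxy-3,7,11-trimethyldodeca-2,6,10-trien-1-yl acetate
Product: 4 (2E,6E,10E)-12-acetoxy-2,6,10-trimethyldodeca-2,6,10-trienoic acid, via enal 3 (not isolated)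
Conditions: TEMPO (0.2 equiv), PhI(OAc)2 (2.4 equiv), MeCN/H2O 1:1, rt
Reagents that add atoms: water O
Why: Oxoammonium (TEMPO) oxidation in aqueous MeCN should take the allylic alcohol through the enal and its hydrate to the acid without touching the trisubstituted alkenes or the acetate, keeping the E geometry needed in step 3.

Step 3
Reactants: 4 (2E,6E,10E)-12-acetoxy-2,6,10-trimethyldodeca-2,6,10-trienoic acid
Product: 5 (2S,6E,10E)-12-acetoxy-2,6,10-trimethyldodeca-6,10-dienoic acid
Conditions: H2 (4 atm), Ru(OAc)2[(S)-H8-BINAP] (0.5 mol %), MeOH, 20 °C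
Reagents that add atoms: none
Why: Carboxylate-directed asymmetric hydrogenation should reduce only the conjugated C=C of this tiglic-acid-type substrate and set C7 as S under catalyst control, the (S)-H8-BINAP complex being the antipode that converts tiglic acid into (S)-2-methylbutanoic acid.

Step 4
Reactants: 5 (2S,6E,10E)-12-acetoxy-2,6,10-trimethyldodeca-6,10-dienoic acid
Product: 6 (2E,6E,11S)-3,7,11-trimethyldodeca-2,6-diene-1,12-diol
Conditions: LiAlH4, THF, 0 °C to rt; aqueous NaOH work-up
Reagents that add atoms: none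
Why: Hydride reduction should convert the acid into the primary alcohol and cleave the acetate in the same operation, leaving the isolated alkenes and the stereocentre untouched.

Step 5
Reactants: 6 (2E,6E,11S)-3,7,11-trimethyldodeca-2,6-diene-1,12-diol
Product: 7 (2S,6E,10E)-12-chloro-2,6,10-trimethyldodeca-6,10-dien-1-ol
Conditions: NCS (2.2 equiv), Me2S (2.5 equiv), CH2Cl2, −20 to 0 °C; aqueous work-up
Reagents that add atoms: N-chlorosuccinimide O=C1CCC(=O)N1Cl
Why: Corey–Kim chlorination converts allylic alcohols into chlorides without allylic transposition, whereas the saturated primary alcohol only forms an alkoxysulfonium salt that should revert to the alcohol on aqueous work-up.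

Step 6
Reactants: 8 furan-3-ylmethanol
Product: 9 3-(chloromethyl)furan
Conditions: SOCl2, pyridine, Et2O, 0 °C; used at once
Reagents that add atoms: thionyl chloride O=S(Cl)Cl
Why: Buffered chlorodehydroxylation of the primary furylmethyl alcohol should give the labile chloride, which is carried directly into the Grignard formation.

Step 7
Reactants: 9 3-(chloromethyl)furan; 7 (2S,6E,10E)-12-chloro-2,6,10-trimethyldodeca-6,10-dien-1-ol
Product: 11 (2S,6E,10E)-13-(furan-3-yl)-2,6,10-trimethyltrideca-6,10-dien-1-ol, via Grignard reagent 10 (not isolated)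
Conditions: Mg, THF, rt; then 7 (0.4 equiv), Li2CuCl4 (5 mol %), THF, 0 °C
Reagents that add atoms: none
Why: Li2CuCl4-catalysed (Kochi-type) Grignard cross-coupling with the primary allylic chloride should occur at the α-carbon with retention of the E alkene, the first equivalent of Grignard reagent only deprotonating the free alcohol.

Step 8
Reactants: 11 (2S,6E,10E)-13-(furan-3-yl)-2,6,10-trimethyltrideca-6,10-dien-1-ol
Product: 12 (2S,6E,10E)-13-(furan-3-yl)-2,6,10-trimethyltrideca-6,10-dienal
Conditions: Dess–Martin periodinane, NaHCO3, CH2Cl2, 0 °C; used crude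
Reagents that add atoms: none
Why: Buffered Dess–Martin oxidation is non-enolising, so the α-branched aldehyde should form without epimerisation at C7 and without attack on the furan or the alkenes.

Step 9
Reactants: 12 (2S,6E,10E)-13-(furan-3-yl)-2,6,10-trimethyltrideca-6,10-dienal
Product: 13 3-[(3E,7E,12S)-4,8,12-trimethyltetradeca-3,7-dien-13-yn-1-yl]furan
Conditions: dimethyl (1-diazo-2-oxopropyl)phosphonate, K2CO3, MeOH, 0 °C to rt
Reagents that add atoms: dimethyl (1-diazo-2-oxopropyl)phosphonate (Ohira–Bestmann reagent) COP(=O)(OC)C(=[N+]=[N-])C(C)=O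
Why: Seyferth–Gilbert homologation with the Ohira–Bestmann reagent adds the carbon that becomes C5 and, run cold, should keep the configuration of the α-methyl aldehyde.

Step 10
Reactants: 14 methyl 3-bromo-2-methylpropanoate (racemic)
Product: 15 methyl 2-methyl-3-nitropropanoate (racemic)
Conditions: NaNO2, phloroglucinol, DMSO, rt
Reagents that add atoms: sodium nitrite [Na+].[O-]N=O
Why: Kornblum substitution of the primary bromide by nitrite (phloroglucinol scavenging nitrite ester) should give the primary nitro ester; its stereocentre is irrelevant because this carbon becomes sp2 C3.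

Step 11
Reactants: 15 methyl 2-methyl-3-nitropropanoate
Product: 16 2-methyl-3-nitropropanoic acid (racemic)
Conditions: 6 M HCl, 60 °C
Reagents that add atoms: water O
Why: Acid-catalysed ester hydrolysis is chosen because base would eliminate HNO2 from the β-nitro ester.

Step 12
Reactants: 13 3-[(3E,7E,12S)-4,8,12-trimethyltetradeca-3,7-dien-13-yn-1-yl]furan; 16 2-methyl-3-nitropropanoic acid
Product: 17 (1Z,3S,7E,11E)-14-(furan-3-yl)-3,7,11-trimethyltetradeca-1,7,11-trien-1-yl 2-methyl-3-nitropropanoate
Conditions: Ru(2-methylallyl)2(dppb) (2 mol %; dppb = Ph2P(CH2)4PPh2), toluene, 65 °C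
Reagents that add atoms: none
Why: Ruthenium-catalysed anti-Markovnikov addition of a carboxylic acid to a terminal alkyne through a ruthenium vinylidene should give the (Z)-enol ester, forming the O1–C5 bond and leaving the furan, the internal alkenes and the nitro group untouched.

Step 13
Reactants: 17 (1Z,3S,7E,11E)-14-(furan-3-yl)-3,7,11-trimethyltetradeca-1,7,11-trien-1-yl 2-methyl-3-nitropropanoate
Product: 19 (3S,3aS)-3-[(2S,6E,10E)-13-(furan-3-yl)-6,10-dimethyltrideca-6,10-dien-2-yl]-6-methyl-3a,6-dihydro-3H-furo[3,4-c]isoxazol-5-one, via nitrile oxide 18 (not isolated)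
Conditions: PhNCO (3 equiv), Et3N (0.2 equiv), toluene, 80 °C, 0.005 M, slow addition of 17
Reagents that add atoms: none
Why: Mukaiyama dehydration of the primary nitro group gives nitrile oxide 18, whose carbon (C4) and oxygen add in a concerted, suprafacial way across the tethered enol-ester alkene C5=C6; the closest known reaction type is the intramolecular nitrile oxide–alkene cycloaddition of 5-hexenyl-type nitrile oxides to bicyclo[3.3.0] isoxazolines. Two rings close at once, the γ-lactone through the C4–C5 bond (5-exo with respect to the alkene, three-atom tether C3–C2–O1) and the isoxazoline through the O–C6 bond. The new stereocentres C5 and C6 are controlled by the Z geometry of the enol ester, which keeps O1 and C7 cis (H-5 and H-6 cis); the face of attack relative to C7 and the epimerisable C3 centre do not matter, because C3 becomes sp2 in step 14 and C5/C6 become sp2 in step 16. The step needs C4–C5 rather than C4–C6 bonding, against the electronic bias of an enol ester; the short tether should secure this, since the other mode would place the C=N bond at a bridgehead of a bicyclo[3.2.1] skeleton. The two trisubstituted alkenes and the furan are remote and poorer dipolarophiles, and slow generation at high dilution is meant to suppress dimerisation of 18 to the furoxan.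

Step 14
Reactants: 19 (3S,3aS)-3-[(2S,6E,10E)-13-(furan-3-yl)-6,10-dimethyltrideca-6,10-dien-2-yl]-6-methyl-3a,6-dihydro-3H-furo[3,4-c]isoxazol-5-one
Product: 21 (5R)-5-[(1S,2S,6E,10E)-13-(furan-3-yl)-1-hydroxy-2,6,10-trimethyltrideca-6,10-dien-1-yl]-4-hydroxy-3-methylfuran-2(5H)-one, via aminofuranone 20 (not isolated)
Conditions: Mo(CO)6, MeCN/H2O 15:1, 80 °C; then 1 M HCl, THF, rt
Reagents that add atoms: water O
Why: Mo(CO)6 cleaves the isoxazoline N–O bond reductively, and the β-hydroxy imine, which may rest as the vinylogous carbamate 20, should be hydrolysed by dilute acid to the 3-methyltetronic acid without change at C5/C6, the alkenes or the furan.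

Step 15
Reactants: 21 (5R)-5-[(1S,2S,6E,10E)-13-(furan-3-yl)-1-hydroxy-2,6,10-trimethyltrideca-6,10-dien-1-yl]-4-hydroxy-3-methylfuran-2(5H)-one; 22 octadecanoyl chloride (stearoyl chloride)
Product: 23 (2R)-2-[(1S,2S,6E,10E)-13-(furan-3-yl)-1-hydroxy-2,6,10-trimethyltrideca-6,10-dien-1-yl]-4-methyl-5-oxo-2,5-dihydrofuran-3-yl octadecanoate
Conditions: Et3N (1.05 equiv), CH2Cl2, −40 to 0 °C
Reagents that add atoms: none
Why: The tetronate anion should be O-acylated at O4 by the acid chloride far faster than the hindered secondary alcohol, C-acylation being blocked by the C3 methyl group.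

Step 16
Reactants: 23 (2R)-2-[(1S,2S,6E,10E)-13-(furan-3-yl)-1-hydroxy-2,6,10-trimethyltrideca-6,10-dien-1-yl]-4-methyl-5-oxo-2,5-dihydrofuran-3-yl octadecanoate
Product: 25 (2E)-2-[(2S,6E,10E)-13-(furan-3-yl)-2,6,10-trimethyltrideca-6,10-dien-1-ylidene]-4-methyl-5-oxo-2,5-dihydrofuran-3-yl octadecanoate, via sulfamate ester 24 (not isolated)
Conditions: Burgess reagent (1.5 equiv), toluene, rt then 50 °C, dark
Reagents that add atoms: none
Why: The Burgess reagent converts the secondary alcohol into a sulfamate ester that eliminates thermally in a syn (Ei) fashion with the acidic C5 hydrogen, so the C5/C6 relationship set in step 13 should translate into the E ylidene (C7 cis to C4) under neutral conditions that spare C7 and the product geometry.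

Compound list
1 | (2E,6E)-3,7,11-trimethyldodeca-2,6,10-trien-1-yl acetate (farnesyl acetate) | CC(C)=CCC/C(C)=C/CC/C(C)=C/COC(C)=O | starting material
2 | (2E,6E,10E)-12-hydroxy-3,7,11-trimethyldodeca-2,6,10-trien-1-yl acetate | OC/C(C)=C/CC/C(C)=C/CC/C(C)=C/COC(C)=O | intermediate
3 | (2E,6E,10E)-3,7,11-trimethyl-12-oxododeca-2,6,10-trien-1-yl acetate (enal, not isolated) | O=C/C(C)=C/CC/C(C)=C/CC/C(C)=C/COC(C)=O | intermediate
4 | (2E,6E,10E)-12-acetoxy-2,6,10-trimethyldodeca-2,6,10-trienoic acid | OC(=O)/C(C)=C/CC/C(C)=C/CC/C(C)=C/COC(C)=O | intermediate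
5 | (2S,6E,10E)-12-acetoxy-2,6,10-trimethyldodeca-6,10-dienoic acid | OC(=O)[C@@H](C)CCC/C(C)=C/CC/C(C)=C/COC(C)=O | intermediate
6 | (2E,6E,11S)-3,7,11-trimethyldodeca-2,6-diene-1,12-diol | OC[C@@H](C)CCC/C(C)=C/CC/C(C)=C/CO | intermediate
7 | (2S,6E,10E)-12-chloro-2,6,10-trimethyldodeca-6,10-dien-1-ol | OC[C@@H](C)CCC/C(C)=C/CC/C(C)=C/CCl | intermediate
8 | furan-3-ylmethanol | OCc1ccoc1 | starting material
9 | 3-(chloromethyl)furan | ClCc1ccoc1 | intermediate
10 | (furan-3-ylmethyl)magnesium chloride (not isolated) | Cl[Mg]Cc1ccoc1 | intermediate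
11 | (2S,6E,10E)-13-(furan-3-yl)-2,6,10-trimethyltrideca-6,10-dien-1-ol | OC[C@@H](C)CCC/C(C)=C/CC/C(C)=C/CCc1ccoc1 | intermediate
12 | (2S,6E,10E)-13-(furan-3-yl)-2,6,10-trimethyltrideca-6,10-dienal | O=C[C@@H](C)CCC/C(C)=C/CC/C(C)=C/CCc1ccoc1 | intermediate
13 | 3-[(3E,7E,12S)-4,8,12-trimethyltetradeca-3,7-dien-13-yn-1-yl]furan | C#C[C@@H](C)CCC/C(C)=C/CC/C(C)=C/CCc1ccoc1 | intermediate
14 | methyl 3-bromo-2-methylpropanoate (racemic) | COC(=O)C(C)CBr | starting material
15 | methyl 2-methyl-3-nitropropanoate (racemic) | COC(=O)C(C)C[N+](=O)[O-] | intermediate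
16 | 2-methyl-3-nitropropanoic acid (racemic) | OC(=O)C(C)C[N+](=O)[O-] | intermediate
17 | (1Z,3S,7E,11E)-14-(furan-3-yl)-3,7,11-trimethyltetradeca-1,7,11-trien-1-yl 2-methyl-3-nitropropanoate (both epimers at the acyl α-carbon) | [O-][N+](=O)CC(C)C(=O)O/C=C\[C@@H](C)CCC/C(C)=C/CC/C(C)=C/CCc1ccoc1 | intermediate
18 | (1Z,3S,7E,11E)-14-(furan-3-yl)-3,7,11-trimethyltetradeca-1,7,11-trien-1-yl 2-cyanopropanoate N-oxide (nitrile oxide, not isolated) | [O-][N+]#CC(C)C(=O)O/C=C\[C@@H](C)CCC/C(C)=C/CC/C(C)=C/CCc1ccoc1 | intermediate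
19 | (3S,3aS)-3-[(2S,6E,10E)-13-(furan-3-yl)-6,10-dimethyltrideca-6,10-dien-2-yl]-6-methyl-3a,6-dihydro-3H-furo[3,4-c]isoxazol-5-one (H-3 and H-3a cis; one of two facial diastereomers drawn, both with the same C3/C3a relationship; epimers at C6) | CC1C(=O)O[C@@H]2[C@H]([C@@H](C)CCC/C(C)=C/CC/C(C)=C/CCc3ccoc3)ON=C12 | intermediate
20 | (5S)-4-amino-5-[(1S,2S,6E,10E)-13-(furan-3-yl)-1-hydroxy-2,6,10-trimethyltrideca-6,10-dien-1-yl]-3-methylfuran-2(5H)-one (not isolated; same spatial arrangement at C5 as 21, the descriptor differs only through the priority rules) | CC1=C(N)[C@H](OC1=O)[C@@H](O)[C@@H](C)CCC/C(C)=C/CC/C(C)=C/CCc2ccoc2 | intermediate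
21 | (5R)-5-[(1S,2S,6E,10E)-13-(furan-3-yl)-1-hydroxy-2,6,10-trimethyltrideca-6,10-dien-1-yl]-4-hydroxy-3-methylfuran-2(5H)-one | CC1=C(O)[C@H](OC1=O)[C@@H](O)[C@@H](C)CCC/C(C)=C/CC/C(C)=C/CCc2ccoc2 | intermediate
22 | octadecanoyl chloride (stearoyl chloride) | CCCCCCCCCCCCCCCCCC(=O)Cl | starting material
23 | (2R)-2-[(1S,2S,6E,10E)-13-(furan-3-yl)-1-hydroxy-2,6,10-trimethyltrideca-6,10-dien-1-yl]-4-methyl-5-oxo-2,5-dihydrofuran-3-yl octadecanoate | CCCCCCCCCCCCCCCCCC(=O)OC1=C(C)C(=O)O[C@@H]1[C@@H](O)[C@@H](C)CCC/C(C)=C/CC/C(C)=C/CCc2ccoc2 | intermediate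
24 | (2R)-2-[(1S,2S,6E,10E)-13-(furan-3-yl)-1-{[(methoxycarbonyl)sulfamoyl]oxy}-2,6,10-trimethyltrideca-6,10-dien-1-yl]-4-methyl-5-oxo-2,5-dihydrofuran-3-yl octadecanoate (sulfamate ester, not isolated) | CCCCCCCCCCCCCCCCCC(=O)OC1=C(C)C(=O)O[C@@H]1[C@@H](OS(=O)(=O)NC(=O)OC)[C@@H](C)CCC/C(C)=C/CC/C(C)=C/CCc2ccoc2 | intermediate
25 | (2E)-2-[(2S,6E,10E)-13-(furan-3-yl)-2,6,10-trimethyltrideca-6,10-dien-1-ylidene]-4-methyl-5-oxo-2,5-dihydrofuran-3-yl octadecanoate | CCCCCCCCCCCCCCCCCC(=O)OC1=C(C)C(=O)O/C1=C/[C@@H](C)CCC/C(C)=C/CC/C(C)=C/CCc1ccoc1 | target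

Total step count: 16. Longest linear sequence: 13 steps (1, 2, 3, 4, 5, 7, 8, 9, 12, 13, 14, 15, 16, from farnesyl acetate 1 to 25).

Steps most likely to fail

Step 13. The cyclisation must pass through the less stable rotamer of the ester tether, forces the nitrile oxide carbon onto the oxygen-bearing alkene carbon against the electronic preference, and places the branched chain on the concave face. It may therefore be slow enough for nitrile oxide dimerisation to take over. The fallback uses known chemistry and gives up the cycloaddition, forming the C5–C6 bond instead. It sets out from aldehyde 12. 4-(Allyloxy)-3-methylfuran-2(5H)-one F1 would be made from commercial 4-hydroxy-3-methylfuran-2(5H)-one by Mitsunobu O-allylation (allyl alcohol, PPh3, DIAD). F1 would be deprotonated at C5 with LiN(iPr)2 in THF at −78 °C and added to 12 in a vinylogous aldol addition. The allyl ether aldol adduct F2 that has the C5/C6 relative configuration of 21 would be separated from its diastereomers by chromatography. Deallylation with Pd(PPh3)4 and morpholine would bring it back to the route at 21.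

Step 16. Deprotonation at the acidic C5 position may run ahead of the concerted syn elimination (E1cB through the furanolate), which would scramble the geometry toward the more stable Z ylidene. Elimination toward C7 and migration of the stearoyl group to the neighbouring oxygen are further possible leaks. The fallback sets out from 23. Appel-type iodination with inversion at C6 (PPh3, I2, imidazole) would give the C6-inverted iodide F3. Its anti-periplanar E2 dehydroiodination with DBU in toluene at low temperature leads to the same E alkene and rejoins the route at 25.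

Step 12. The acidic nitroalkane may deactivate the ruthenium catalyst, and the branched propargylic position may erode the anti-Markovnikov and Z selectivity of the addition. The fallback sets out from alkyne 13. Rhodium-catalysed trans-hydroboration ([Rh(cod)Cl]2, P(iPr)3, Et3N, pinacolborane) would give the (Z)-alkenyl pinacol boronate F4. KHF2 in aqueous MeOH would convert it into the potassium (Z)-alkenyltrifluoroborate F5. Copper-catalysed oxidative C–O coupling of F5 with acid 16 (CuBr, DMAP, O2, 4 Å molecular sieves, MeCN) would give the enol ester with retention of geometry, rejoining the route at 17.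

Further compounds
F1 | step 13 | 4-(allyloxy)-3-methylfuran-2(5H)-one | CC1=C(OCC=C)COC1=O
F2 | step 13 | (5R)-4-(allyloxy)-5-[(1S,2S,6E,10E)-13-(furan-3-yl)-1-hydroxy-2,6,10-trimethyltrideca-6,10-dien-1-yl]-3-methylfuran-2(5H)-one | CC1=C(OCC=C)[C@H](OC1=O)[C@@H](O)[C@@H](C)CCC/C(C)=C/CC/C(C)=C/CCc2ccoc2
F3 | step 16 | (2S)-2-[(1R,2S,6E,10E)-13-(furan-3-yl)-1-iodo-2,6,10-trimethyltrideca-6,10-dien-1-yl]-4-methyl-5-oxo-2,5-dihydrofuran-3-yl octadecanoate | CCCCCCCCCCCCCCCCCC(=O)OC1=C(C)C(=O)O[C@@H]1[C@H](I)[C@@H](C)CCC/C(C)=C/CC/C(C)=C/CCc2ccoc2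
F4 | step 12 | 2-[(1Z,3S,7E,11E)-14-(furan-3-yl)-3,7,11-trimethyltetradeca-1,7,11-trien-1-yl]-4,4,5,5-tetramethyl-1,3,2-dioxaborolane | CC1(C)OB(/C=C\[C@@H](C)CCC/C(C)=C/CC/C(C)=C/CCc2ccoc2)OC1(C)C
F5 | step 12 | potassium trifluoro[(1Z,3S,7E,11E)-14-(furan-3-yl)-3,7,11-trimethyltetradeca-1,7,11-trien-1-yl]borate | [K+].F[B-](F)(F)/C=C\[C@@H](C)CCC/C(C)=C/CC/C(C)=C/CCc1ccoc1
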